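**Retrosynthetic overview**
- The C15 hydroxyl is released last by desilylation. This silyl ether is the only protecting group in the route.
- Key disconnection: the C3–O bond of the 3,10-oxa bridge. The furanone opens to a ten-membered γ-hydroxy-ynone, which comes from a vinyl iodide, a terminal alkyne and CO.
- The C8–O ester bond comes from an invertive Mitsunobu reaction with (R)-2-methylbutanoic acid. The C7–C8 bond comes from Barbier allylation of a β-hydroxy aldehyde by a bromomethylbutenolide.
- The butenolide comes from C6–O esterification and ring-closing metathesis on an (S)-enynol made from acrolein. The aldehyde comes from Sharpless epoxidation (C10–O) of a six-carbon enynol.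
- Ring order: lactone (ring C), then the ten-membered carbocycle (ring A), then the furanone (ring B) by transannular C–O closure.

Assumption: the silyl propargyl ether, 2-(bromomethyl)acrylic acid, the (Z)-enynol and enantiopure (R)-2-methylbutanoic acid are bought as such.
Locants C1–C15 follow germacrane numbering of the target: C1 ketone, C3 and C10 bridge carbons, C6 lactone carbinol, C8 ester carbinol.

**Fragment A (bromobutenolide)**

Step 1
Reactants: 1 tert-butyldimethyl(prop-2-yn-1-yloxy)silane; 2 acrolein
Product: 4 (3S)-6-[(tert-butyldimethylsilyl)oxy]hex-1-en-4-yn-3-ol, via alkynyl(methyl)zinc 3 (not isolated)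
Conditions: Me2Zn (3 equiv), (R,R)-ProPhenol (10 mol%), Ph3P=O (20 mol%), toluene, 0 °C; 1 (2.5 equiv) premixed 1 h, then 2
Reagents that add atoms: none
Why: Catalytic asymmetric alkynylation (dinuclear zinc–ProPhenol): the chiral zinc pocket delivers 3 to one face of the enal and sets C6, labelled S here and R in the target only because CIP priorities change later; the sense is confirmed by Mosher analysis and the antipodal ligand is equally available.

Step 2
Reactants: 4 (3S)-enynol
Product: 6 (3S,4Z)-6-[(tert-butyldimethylsilyl)oxy]-5-iodohexa-1,4-dien-3-ol, via cyclic sodium alkenylalanate 5 (not isolated)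
Conditions: NaAlH2(OCH2CH2OMe)2 (1.2 equiv), THF, 0 °C; then NIS, −78 °C
Reagents that add atoms: N-iodosuccinimide, O=C1CCC(=O)N1I
Why: Hydroxyl-directed trans-hydroalumination/iodination: the C6 alkoxide carries Al–H to the alkyne so that aluminium ends on the distal carbon C4 in five-membered alanate 5, and iodination with retention gives only the Z-iodide, which fixes the C4=C5 geometry.

Step 3
Reactants: 6 (3S,4Z)-iodo dienol; 7 2-(bromomethyl)prop-2-enoic acid
Product: 8 (3S,4Z)-6-[(tert-butyldimethylsilyl)oxy]-5-iodohexa-1,4-dien-3-yl 2-(bromomethyl)prop-2-enoate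
Conditions: DCC, DMAP (5 mol%), CH2Cl2, 0 °C
Reagents that add atoms: none
Why: Steglich esterification: carbodiimide activation acylates the alcohol on oxygen, so the C6–O bond of the later lactone forms with retention at C6, and low temperature with little DMAP spares the allylic bromide.

Step 4
Reactants: 8 bromomethylacrylate ester
Product: 9 (5S)-3-(bromomethyl)-5-[(1Z)-3-[(tert-butyldimethylsilyl)oxy]-2-iodoprop-1-en-1-yl]furan-2(5H)-one
Conditions: second-generation Hoveyda–Grubbs catalyst (5 mol%), toluene, 70 °C, argon sparge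
Reagents that add atoms: none
Why: Ring-closing metathesis: the catalyst loads on the monosubstituted vinyl group and closes onto the 1,1-disubstituted acrylate to give the butenolide (ring C) with loss of ethene, while the trisubstituted iodoalkene, the C–Br bond and C6 are untouched.

**Fragment B (aldehyde)**

Step 5
Reactants: 10 (2Z)-3-methylpent-2-en-4-yn-1-ol
Product: 11 [(2S,3R)-3-ethynyl-3-methyloxiran-2-yl]methanol
Conditions: Ti(OiPr)4 (10 mol%), L-(+)-DIPT (12 mol%), TBHP (decane), 4 Å MS, CH2Cl2, −20 °C
Reagents that add atoms: tert-butyl hydroperoxide, CC(C)(C)OO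
Why: Sharpless asymmetric epoxidation: the titanium–L-(+)-tartrate complex binds the allylic alcohol and delivers oxygen to the face that gives the 2S epoxide (same sense as for nerol), which creates the tertiary C10–O bond in the configuration of the target; the alkyne is inert.

Step 6
Reactants: 11 epoxy alcohol
Product: 12 (3S)-3-methylpent-4-yne-1,3-diol
Conditions: NaAlH2(OCH2CH2OMe)2 (1.05 equiv), THF, −20 to 0 °C
Reagents that add atoms: none
Why: Hydroxyl-directed epoxide reduction: one hydride is used by the O–H and the other is delivered from the C8 alkoxyaluminate to the adjacent secondary epoxide carbon C9 (SN2), so the C10–O bond and its configuration stay and no hydride remains to reduce the alkyne.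

Step 7
Reactants: 12 (3S)-diol
Product: 13 (3S)-3-hydroxy-3-methylpent-4-ynal
Conditions: TEMPO (10 mol%), PhI(OAc)2 (1.1 equiv), CH2Cl2, 23 °C; used crude
Reagents that add atoms: none
Why: Oxoammonium (TEMPO) oxidation: only the primary alcohol can be oxidised, and the near-neutral medium avoids retro-aldol cleavage and leaves C10 unchanged.

**Union and endgame**

Step 8
Reactants: 9 bromobutenolide; 13 (3S)-aldehyde (1.5 equiv)
Product: 15 (4R,5S)-4-[(1S,3S)-1,3-dihydroxy-3-methylpent-4-yn-1-yl]-5-[(1Z)-3-[(tert-butyldimethylsilyl)oxy]-2-iodoprop-1-en-1-yl]-3-methylideneoxolan-2-one, via allylzinc bromide 14 (not isolated)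
Conditions: Zn dust (3 equiv), THF/sat. aq NH4Cl 2:1, 0 to 23 °C
Reagents that add atoms: none
Why: Barbier allylation (SE2′): 14 attacks the aldehyde through C7 on the face opposite the C6 side chain (trans lactone, 7R) and creates the exocyclic methylene, and because the ring fixes an E-type allyl geometry the closed chair transition state gives the anti carbinol (8S); vinyl iodide, alkyne and free hydroxyls tolerate zinc in water.

Step 9
Reactants: 15 (8S)-diol; 16 (2R)-2-methylbutanoic acid
Product: 17 (1R,3S)-3-hydroxy-1-{(2S,3R)-2-[(1Z)-3-[(tert-butyldimethylsilyl)oxy]-2-iodoprop-1-en-1-yl]-4-methylidene-5-oxooxolan-3-yl}-3-methylpent-4-yn-1-yl (2R)-2-methylbutanoate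
Conditions: 16 (3 equiv), PPh3 (3 equiv), DIAD (3 equiv), toluene, 0 to 23 °C
Reagents that add atoms: none
Why: Mitsunobu esterification: the carboxylate displaces the activated C8 oxygen by SN2, so the C8–O ester bond forms with inversion (8S to 8R), the tertiary C10 hydroxyl cannot react, and the stereocentre of the acid is not touched.

Step 10
Reactants: 17 seco iodo-alkyne ester
Product: 19 15-O-tert-butyldimethylsilyl ether of the target (6R,7R,8R,10S; 4Z), via ten-membered ynone 18 (not isolated)
Conditions: PdCl2(PPh3)2 (10 mol%), CuI (10 mol%), Et3N (3 equiv), CO (1 atm), THF, 30 °C, 17 added over 12 h to 1 mM; short silica plug; then (4-CF3C6H4)3PAuCl/AgOTf (5 mol% each), H2O (2 equiv), toluene, 23 °C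
Reagents that add atoms: carbon monoxide, [C-]#[O+]; water, O
Why: Proposed new method: a macrocyclising carbonylative Sonogashira coupling ended by a transannular C–O closure, in which zerovalent palladium inserts into the C4–I bond, CO insertion is enforced because direct coupling would need a nine-membered enyne, the copper acetylide of the tertiary carbinol transmetallates at pseudo-high dilution and reductive elimination gives the bent ynone 18, whose strain is released when cationic gold triggers addition of water at C1 and the C10 hydroxyl adds across the ring to the C3 carbonyl and loses water, so that the C3–O bond locks rings A and B without touching a stereocentre (the carbon of CO becomes C3 and the oxygen of water becomes the C1 ketone); the closest known reactions are the intermolecular carbonylative Sonogashira coupling, the gold-catalysed cycloisomerisation of acyclic γ-hydroxy-ynones to 3(2H)-furanones and palladium-mediated closures of ten-membered enediynes.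

Step 11
Reactants: 19 silyl ether
Product: 20 target CNP0307052.2
Conditions: HF·pyridine, pyridine/THF, 0 °C
Reagents that add atoms: none
Why: Fluoride-mediated desilylation: buffered HF cleaves only the Si–O bond and leaves the α-methylene lactone, the ester, the furanone and all stereocentres unchanged.

**Compound list**
1 | tert-butyldimethyl(prop-2-yn-1-yloxy)silane | C#CCO[Si](C)(C)C(C)(C)C | starting material
2 | acrolein | C=CC=O | starting material
3 | methyl{3-[(tert-butyldimethylsilyl)oxy]prop-1-yn-1-yl}zinc | C[Zn]C#CCO[Si](C)(C)C(C)(C)C | intermediate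
4 | (3S)-6-[(tert-butyldimethylsilyl)oxy]hex-1-en-4-yn-3-ol | O[C@@H](C=C)C#CCO[Si](C)(C)C(C)(C)C | intermediate
5 | sodium 1,2-oxaluminol-3-ene alanate (O–Al–C4=C5–C6 ring, two 2-methoxyethoxy ligands, vinyl on C6) | C=C[C@@H]1O[Al-](OCCOC)(OCCOC)C(CO[Si](C)(C)C(C)(C)C)=C1.[Na+] | intermediate
6 | (3S,4Z)-6-[(tert-butyldimethylsilyl)oxy]-5-iodohexa-1,4-dien-3-ol | O[C@@H](C=C)/C=C(/CO[Si](C)(C)C(C)(C)C)I | intermediate
7 | 2-(bromomethyl)prop-2-enoic acid | C=C(CBr)C(=O)O | starting material
8 | (3S,4Z)-6-[(tert-butyldimethylsilyl)oxy]-5-iodohexa-1,4-dien-3-yl 2-(bromomethyl)prop-2-enoate | C=C(CBr)C(=O)O[C@@H](C=C)/C=C(/CO[Si](C)(C)C(C)(C)C)I | intermediate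
9 | (5S)-3-(bromomethyl)-5-[(1Z)-3-[(tert-butyldimethylsilyl)oxy]-2-iodoprop-1-en-1-yl]furan-2(5H)-one | O=C1O[C@@H](C=C1CBr)/C=C(/CO[Si](C)(C)C(C)(C)C)I | intermediate
10 | (2Z)-3-methylpent-2-en-4-yn-1-ol | C#C/C(C)=C\CO | starting material
11 | [(2S,3R)-3-ethynyl-3-methyloxiran-2-yl]methanol | C#C[C@]1(C)[C@H](CO)O1 | intermediate
12 | (3S)-3-methylpent-4-yne-1,3-diol | C#C[C@](C)(CCO)O | intermediate
13 | (3S)-3-hydroxy-3-methylpent-4-ynal | C#C[C@](C)(CC=O)O | intermediate
14 | allylzinc bromide derived from 9 (Zn in place of the C–Br bond) | O=C1O[C@@H](C=C1C[Zn]Br)/C=C(/CO[Si](C)(C)C(C)(C)C)I | intermediate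
15 | (4R,5S)-4-[(1S,3S)-1,3-dihydroxy-3-methylpent-4-yn-1-yl]-5-[(1Z)-3-[(tert-butyldimethylsilyl)oxy]-2-iodoprop-1-en-1-yl]-3-methylideneoxolan-2-one | C=C1C(=O)O[C@H](/C=C(/CO[Si](C)(C)C(C)(C)C)I)[C@H]1[C@@H](O)C[C@](C)(O)C#C | intermediate
16 | (2R)-2-methylbutanoic acid | CC[C@@H](C)C(=O)O | starting material
17 | (8R)-(2R)-2-methylbutanoate of the seco iodo-alkyne (full name in step 9) | C=C1C(=O)O[C@H](/C=C(/CO[Si](C)(C)C(C)(C)C)I)[C@H]1[C@H](OC(=O)[C@H](C)CC)C[C@](C)(O)C#C | intermediate
18 | (6R,7R,8R,10S,4Z)-15-[(tert-butyldimethylsilyl)oxy]-10-hydroxy-8-[(2R)-2-methylbutanoyloxy]-3-oxogermacra-4,11(13)-dien-1-yn-6,12-olide | C=C1C(=O)O[C@@H]2/C=C(/CO[Si](C)(C)C(C)(C)C)C(=O)C#C[C@@](C)(O)C[C@@H](OC(=O)[C@H](C)CC)[C@@H]12 | intermediate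
19 | 15-O-tert-butyldimethylsilyl ether of the target | C=C1C(=O)O[C@@H]2/C=C(/CO[Si](C)(C)C(C)(C)C)C3=CC(=O)[C@](C)(C[C@@H](OC(=O)[C@H](C)CC)[C@@H]12)O3 | intermediate
20 | CNP0307052.2, (6R,7R,8R,10S,4Z)-15-hydroxy-8-[(2R)-2-methylbutanoyloxy]-1-oxo-3,10-epoxygermacra-2,4,11(13)-trien-6,12-olide | C=C1C(=O)O[C@@H]2/C=C(/CO)C3=CC(=O)[C@](C)(C[C@@H](OC(=O)[C@H](C)CC)[C@@H]12)O3 | target

**Step count**
- Total: 11 steps.
- Longest linear sequence: 8 steps (steps 1–4 and 8–11). Steps 5–7 run in parallel.

**The three steps most likely to fail**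

Step 10 (the proposed new step). The risks are oligomerisation, failure of the ten-membered reductive elimination, and insertion of the acylpalladium into the exocyclic methylene. The fallback uses known chemistry and closes the ring at a different bond. It sets out from 9 and 13 and comes back at 19. The bromide of 9 is hydrolysed (Ag2CO3, acetone/H2O) to hydroxymethylbutenolide F1, whose allylic position no longer reacts with zerovalent palladium. An ordinary intermolecular carbonylative Sonogashira coupling with 13 (PdCl2(PPh3)2, CuI, Et3N, CO 1 atm, THF, 23 °C) gives acyclic hydroxy-ynone aldehyde F2. The gold conditions of step 10 convert it into furanone aldehyde F3, and PBr3 (Et2O, −20 °C) gives allylic bromide F4. An intramolecular Barbier allylation (Zn, THF/aq NH4Cl, 2 mM) then closes the ten-membered ring at C7–C8 to macrocyclic carbinol F5, drawn 8S as expected from the closed transition state. Mitsunobu esterification with 16 as in step 9 gives 19.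

Step 9. The risks are a hindered carbinol, a weakly acidic partner, and elimination towards C7.

Step 1. The risks are polymerisation of acrolein and modest enantioselectivity. The fallback sets out from 1 and 2 and comes back at 4. Lithiation of 1 (nBuLi, THF, −78 °C) and addition to 2 gives racemic enynol F6. A Sharpless kinetic resolution (Ti(OiPr)4, L-(+)-DIPT, TBHP 0.6 equiv, 4 Å MS, CH2Cl2, −20 °C) epoxidises the vinyl group of the (R)-enantiomer to epoxy alcohol F7 and leaves (S)-4, which is separated by chromatography.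

**Further compounds**
F1 | step 10 | (5S)-3-(hydroxymethyl)-5-[(1Z)-3-[(tert-butyldimethylsilyl)oxy]-2-iodoprop-1-en-1-yl]furan-2(5H)-one | O=C1O[C@@H](C=C1CO)/C=C(/CO[Si](C)(C)C(C)(C)C)I
F2 | step 10 | acyclic hydroxy-ynone aldehyde (butenolide–C5H=C4(CH2OTBS)–C3(=O)–C≡C–C10(OH)(CH3)–CH2–CHO, 10S) | O=C1O[C@@H](C=C1CO)/C=C(/CO[Si](C)(C)C(C)(C)C)C(=O)C#C[C@@](C)(O)CC=O
F3 | step 10 | furanone aldehyde (2-methyl-2-(2-oxoethyl)-3(2H)-furanone carrying the Z-alkenyl hydroxymethylbutenolide at its C5) | O=C1O[C@@H](C=C1CO)/C=C(/CO[Si](C)(C)C(C)(C)C)C2=CC(=O)[C@](C)(CC=O)O2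
F4 | step 10 | allylic bromide of F3 | O=C1O[C@@H](C=C1CBr)/C=C(/CO[Si](C)(C)C(C)(C)C)C2=CC(=O)[C@](C)(CC=O)O2
F5 | step 10 | macrocyclic (8S)-carbinol, 15-O-silyl ether | C=C1C(=O)O[C@@H]2/C=C(/CO[Si](C)(C)C(C)(C)C)C3=CC(=O)[C@](C)(C[C@H](O)[C@@H]12)O3
F6 | step 1 | racemic 6-[(tert-butyldimethylsilyl)oxy]hex-1-en-4-yn-3-ol | OC(C=C)C#CCO[Si](C)(C)C(C)(C)C
F7 | step 1 | (1S)-4-[(tert-butyldimethylsilyl)oxy]-1-[(2R)-oxiran-2-yl]but-2-yn-1-ol | O[C@H]([C@H]1CO1)C#CCO[Si](C)(C)C(C)(C)C
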